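Positions are given in labdane numbering throughout: ring A = C1–C5 and C10, ring B = C5–C10, side chain C11–C16, C17 on C8, C18 and C19 on C4, C20 on C10.

## The problem

The target is a labda-8,13-diene: a trans-fused decalin (rings A and B) with a tetrasubstituted C8–C9 alkene, a C9 side chain that ends in an (E)-trisubstituted allylic acetate (C13–C14, acetate on C15), and a free carboxylic acid C19 on C4. Three contiguous stereocentres are needed. C4 and C10 are quaternary, with the C19 carboxyl and the C20 methyl 1,3-diaxial on the β-face, and C5 carries its hydrogen on the α-face. C4 has no hydrogen and no neighbour that could correct it, so it must be set first and in absolute terms. It is then the only element that can steer C10, and the two axial β-groups on C4 and C10 together can direct hydrogen to C5 from the α-face. The C13–C14 alkene is too far from the rings to be controlled by them and needs a method that fixes its geometry by itself. Three features are fragile: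

- the allylic acetate, which is ionised by acid or zerovalent palladium and cleaved by hydride or strong nucleophiles;
- the C8–C9 alkene, which migrates under protic acid and makes any leaving group on C11 prone to ionisation and elimination;
- the axial, neopentyl C19 acid, whose esters cannot be saponified, so its protecting group has to leave by alkyl–oxygen cleavage before the acetate is in place.

The enabling feature is that ring B holds the C8–C9 alkene, with C17 on C8 and C11 on C9, directly beside quaternary C10. That is the imprint of a but-2-ynoate on a diene made of the ring A alkene C10–C5 and a vinyl group C6–C7, and the quaternary C10 keeps the resulting cyclohexadiene from aromatising.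

## Retrosynthesis

**Acetate and acid.** Target 22 is cut at the acetyl–oxygen bond to hydroxy acid 21, so that the acetate is installed last and never meets hydride or acid. The allylic alcohol of 21 is traced to the methyl enoate of acid 20, and 20 to its tert-butyl ester 18. Freeing C19 at the enoate stage is preferred over doing it next to an allylic alcohol or acetate, because in 18 the only other π-systems are a deactivated enoate and the C8–C9 alkene. The forward steps must remove a tert-butyl group without protic acid and reduce an enoate beside a hindered carboxylic acid.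

**Side chain.** Enoate 18 is cut at C13–C16 to the (Z)-enol phosphate 17, which is the O-phosphorylated form of β-keto ester 16. Keto ester 16 is cut at C11–C12 into allylic bromide 14 and methyl acetoacetate 15. This is preferred over two neighbours.

- A five-carbon allylic sulfone would also make C11–C12, but its reductive removal passes through an allyl system with two secondary termini next to an allylic oxygen and would scramble alkene position and geometry.
- An olefination of a C13 methyl ketone gives E/Z mixtures.

The enol phosphate–cuprate sequence transfers geometry with retention. The precursor is a bicyclic core whose only side-chain atom is C11. The forward reaction needs a clean SN2 displacement at a hindered but primary allylic carbon.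

**C11 and the ring fusion.** Bromide 14 comes from allylic alcohol 13, and 13 from the methyl ester of diester 12. Two different esters in 12 (methyl at C11, tert-butyl at C19) make this reduction selective. Diester 12 is traced to diene diester 11 by removing the two hydrogens at C5 and C6. The forward hydrogenation must add to the trisubstituted alkene only, and from the α-face.

**Key disconnection.** Adduct 11 is cut at C9–C10 and C7–C8 into diene 9 and methyl but-2-ynoate 10. No other cut delivers the tetrasubstituted alkene, both of its substituents and quaternary C10 in one step from a monocyclic precursor with a single stereocentre. Aldol-type annulations would leave oxygen at the wrong ring B carbons. The forward reaction must be regioselective (C8 to C7, C9 to C10), must add to the diene face opposite the C19 ester, and must overcome the low reactivity of a hindered diene without destroying the tert-butyl ester.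

**The diene.** Diene 9 is cut at C5–C6 into enol triflate 7 and vinylborate 8. Triflate 7 comes from ketone 6, which can enolise only toward C10 because C4 is quaternary. Ketone 6 is cut at C10–C20 to keto ester 5. The C10 centre of 6 is transient, so its configuration does not matter.

**The C4 stereocentre.** Keto ester 5 is cut at C4–C18. The methyl group is introduced on enamine 3, made from keto ester 1 and L-valine tert-butyl ester 2, with imine 4 as the hydrolysed intermediate. A stoichiometric auxiliary is accepted here because the electrophile is the smallest possible one, for which auxiliary-controlled enamine alkylation is the directly precedented case. Catalytic phase-transfer alkylation of 1 is held in reserve. The tert-butyl ester is chosen for C19 from the start: it survives the bases and hydride of the route, it is the bulkiest simple ester for face control in the key step, and it leaves by alkyl–oxygen cleavage.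

## Roads not taken

**Alternative 1:** conjugate alkenylation with enolate trapping, then ring-closing metathesis.
- Cut: C9–C10 and C5–C6 on a ring A enone, with ring B closed later across C8–C9.
- Forward key step: Cu(OTf)2 with a chiral N-heterocyclic carbene ligand transfers the alkenyl group of the aluminium reagent A2 to C10 of 3-methylcyclohex-2-en-1-one A1. The aluminium enolate, activated with MeLi, is trapped at C5 by 3-(trimethylsilyl)but-3-en-2-one A3 to give the trans keto-alkene A4.
- Merits: C10 is set by a catalyst, the trans C5/C10 relationship arises in the trapping step without hydrogenation, and C11 arrives oxygenated.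
- Weak points: ring B must be closed by a metathesis that forms a tetrasubstituted alkene after methylenation at C8. The enolate being trapped sits next to a new quaternary centre. Most seriously, C4 arrives as a ketone, so the quaternary centre with methyl and carboxyl has to be built late over several steps with its own stereochemical problem.
- Comparison: this road is better in absolute control at C10 and does not depend on substrate-controlled facial selectivity. The chosen plan sets against it a C4 centre that carries C19 at the right oxidation level from the second step, and a ring closure that delivers the C8–C9 alkene with both substituents at once.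

**Alternative 2:** epoxide-triggered cationic bicyclisation ending on a β-keto ester.
- Cut: C4–C5 and C9–C10 of an acyclic chain carrying a trisubstituted epoxide, an (E)-alkene and a β-keto ester.
- Forward key step: MeAlCl2 opens the epoxide at C4, the C5–C10 alkene attacks with inversion, and the keto ester carbon C9 captures the C10 cation, giving the trans-fused hydroxy keto ester A5.
- Merits: both rings and C4, C5 and C10 form in one step. The ring fusion and the C4/C10 relationship follow from alkene and epoxide geometry. In this respect it is more certain than the chosen plan and needs no hydrogenation.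
- Weak points: A5 carries a C3 hydroxyl that must be removed, a C8 ketone that must be turned into the methyl-bearing alkene carbon, and C19 as a silyl ether that must be oxidised twice near the end. The acyclic substrate needs an enantiopure epoxide with two different carbon substituents at C4 and a geometrically pure trisubstituted alkene. Epoxide-initiated bicyclisations also lose material to partial cyclisation and rearrangement.
- Comparison: the chosen plan reaches the bicyclic diester in six steps from bought materials with no surplus oxygen. It pays for this with a facial selectivity that alternative 2 does not have to worry about.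

**Alternative 3:** enantioselective quinone Diels–Alder that builds ring A on ring B.
- Cut: C1–C10 and C4–C5.
- Forward key step: the HNTf2 salt of the (R)-proline-derived B-(2-methylphenyl)oxazaborolidine catalyses endo addition of (3E)-penta-1,3-diene A7 to 2,6-dimethylcyclohexa-2,5-diene-1,4-dione A6, giving the cis-fused enedione A8.
- Merits: taken as a single step this is the best-precedented and most selective cycloaddition of the four, it uses the cheapest materials, and it places C10, C20 and C17 at once.
- Weak points: A8 is cis-fused and has carbonyls at C6 and C9. C6 must be deoxygenated and C9 must become the chain-bearing alkene carbon, with the C7–C8 alkene moved to C8–C9. C4 arrives as a tertiary carbon with one methyl and no carboxyl carbon, and making it quaternary with C19 has no direct solution.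
- Comparison: the chosen plan cannot match the catalytic enantiocontrol of this step. It matches the oxidation pattern of the target instead: every carbon of its adduct is at or one step from its final state.

Key step: step 6

## Route

Remarks on the chemistry:
- In step 2 the face of the lithiated enamine that is methylated depends on the ligand at lithium. A weakly binding ligand (THF) is assumed to place the methyl group anti to the isopropyl group of the auxiliary, which gives (S)-5. If the opposite sense is found, D-valine tert-butyl ester is used and no later step changes.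
- Compound 2 is used as the free base, liberated from its commercial hydrochloride.

Step 1
Reactants: 1 tert-butyl 2-oxocyclohexane-1-carboxylate; 2 L-valine tert-butyl ester
Product: 3 tert-butyl 2-{[(2S)-1-tert-butoxy-3-methyl-1-oxobutan-2-yl]amino}cyclohex-1-ene-1-carboxylate
Conditions: BF3·OEt2 (cat.), benzene, reflux, Dean–Stark
Reagents that add atoms: none
Why: Acid-catalysed enamine formation between a β-keto ester and a primary amine gives the hydrogen-bonded vinylogous carbamate; removal of water drives it and the valine stereocentre is not touched.

Step 2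
Reactants: 3 tert-butyl 2-{[(2S)-1-tert-butoxy-3-methyl-1-oxobutan-2-yl]amino}cyclohex-1-ene-1-carboxylate
Product: 5 tert-butyl (1S)-1-methyl-2-oxocyclohexane-1-carboxylate, via methylated imine 4 (not isolated)
Conditions: LiN(iPr)2, toluene, −78 °C; THF (ligand), MeI, −78 → −40 °C; then 1 M aq. HCl, rt
Reagents that add atoms: iodomethane, CI; water, O
Why: Auxiliary-controlled enamine alkylation: N-deprotonation gives a lithium aza-enolate in which lithium is held by nitrogen and both ester carbonyls, so the isopropyl group differentiates the faces of C4 and methyl iodide sets C4 as S; mild aqueous acid then hydrolyses imine 4, frees the auxiliary for recovery and leaves the tert-butyl ester intact.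

Step 3
Reactants: 5 tert-butyl (1S)-1-methyl-2-oxocyclohexane-1-carboxylate
Product: 6 tert-butyl (1S,3RS)-1,3-dimethyl-2-oxocyclohexane-1-carboxylate (both C3 epimers)
Conditions: LiN(iPr)2, THF, −78 °C; MeI, −78 → 0 °C
Reagents that add atoms: iodomethane, CI
Why: Kinetic enolate alkylation: C4 is quaternary, so the base can enolise only toward C10 and methyl iodide installs C20; the new centre forms as both epimers, which is harmless because it becomes trigonal in step 4.

Step 4
Reactants: 6 tert-butyl (1S,3RS)-1,3-dimethyl-2-oxocyclohexane-1-carboxylate
Product: 7 tert-butyl (1S)-1,3-dimethyl-2-[(trifluoromethanesulfonyl)oxy]cyclohex-2-ene-1-carboxylate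
Conditions: KN(SiMe3)2, THF, −78 °C; PhNTf2, −78 → 0 °C
Reagents that add atoms: N-phenylbis(trifluoromethanesulfonimide), O=S(=O)(N(c1ccccc1)S(=O)(=O)C(F)(F)F)C(F)(F)F
Why: Enol triflate formation: the only enolisable hydrogen is the tertiary one at C10, so the potassium enolate and its O-triflate are regiodefined and both epimers of 6 converge on 7, as known for 2,2,6-trisubstituted cyclohexanones.

Step 5
Reactants: 7 tert-butyl (1S)-1,3-dimethyl-2-[(trifluoromethanesulfonyl)oxy]cyclohex-2-ene-1-carboxylate; 8 potassium vinyltrifluoroborate
Product: 9 tert-butyl (1S)-2-ethenyl-1,3-dimethylcyclohex-2-ene-1-carboxylate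
Conditions: PdCl2(dppf) (cat.; dppf = 1,1′-bis(diphenylphosphino)ferrocene), Cs2CO3, THF–H2O, 70 °C
Reagents that add atoms: none
Why: Suzuki–Miyaura coupling: zerovalent palladium inserts into the C5–O bond of the hindered enol triflate and the vinyl group is transferred from boron, as established for fully substituted cyclohexenyl triflates; the base does not harm the tert-butyl ester and C4 is untouched.

Step 6
Reactants: 9 tert-butyl (1S)-2-ethenyl-1,3-dimethylcyclohex-2-ene-1-carboxylate; 10 methyl but-2-ynoate
Product: 11 1-tert-butyl 5-methyl (1S,4aS)-1,4a,6-trimethyl-1,2,3,4,4a,7-hexahydronaphthalene-1,5-dicarboxylate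
Conditions: 10 (5 equiv), CH2Cl2, 13 kbar, 50 °C, 2,6-di-tert-butyl-4-methylphenol (trace)
Reagents that add atoms: none
Why: This is a normal-electron-demand [4+2] cycloaddition, concerted but asynchronous: the methyl-bearing β-carbon of 10 (C8) bonds first to the unsubstituted diene terminus C7, where the HOMO coefficient is largest, and the ester-bearing α-carbon (C9) closes onto the dialkylated terminus C10. The closest known reaction type is the addition of acetylenic esters to 1,3,3-trimethyl-2-vinylcyclohexene-type dienes; high pressure is the standard way to drive such hindered cycloadditions, at a temperature where the tert-butyl ester survives and a 1,5-hydrogen shift from C20 to C7 does not compete. Ring B is closed by the cycloaddition itself, an intermolecular annulation onto ring A with both new σ-bonds formed on one face of the diene, and it emerges as a 1,4-cyclohexadiene that cannot aromatise because C10 is quaternary. The only new stereocentre, C10, is controlled by C4: in the s-cis diene the tert-butoxycarbonyl group should sit pseudoaxial, where it avoids the allylic 1,2-strain with the inside hydrogen at C6 and costs less than an axial methyl group, and the ynoate should approach C10 from the opposite α-face, leaving C20 syn to C19 (C10 S). Regioselectivity is needed and is secured by the polarisation of both partners; facial selectivity is needed and rests on the bulk and pseudoaxial position of the C19 ester, the C10 epimer being a separable diastereomer.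

Step 7
Reactants: 11 1-tert-butyl 5-methyl (1S,4aS)-1,4a,6-trimethyl-1,2,3,4,4a,7-hexahydronaphthalene-1,5-dicarboxylate
Product: 12 1-tert-butyl 5-methyl (1S,4aS,8aR)-1,4a,6-trimethyl-1,2,3,4,4a,7,8,8a-octahydronaphthalene-1,5-dicarboxylate
Conditions: H2 (1 atm), Pd/C, EtOAc, rt
Reagents that add atoms: none
Why: Heterogeneous hydrogenation: the trisubstituted C5–C6 alkene is reduced while the tetrasubstituted, ester-bearing C8–C9 alkene is inert; the axial C20 methyl and C19 ester close the β-face, so hydrogen reaches C5 from the α-face and gives the trans ring fusion (C5 R).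

Step 8
Reactants: 12 1-tert-butyl 5-methyl (1S,4aS,8aR)-1,4a,6-trimethyl-1,2,3,4,4a,7,8,8a-octahydronaphthalene-1,5-dicarboxylate
Product: 13 tert-butyl (1S,4aS,8aR)-5-(hydroxymethyl)-1,4a,6-trimethyl-1,2,3,4,4a,7,8,8a-octahydronaphthalene-1-carboxylate
Conditions: iBu2AlH (2.5 equiv), CH2Cl2, −78 → −20 °C; Rochelle salt work-up
Reagents that add atoms: none
Why: Hydride reduction of an ester to the primary alcohol: the methyl ester at C11 is reduced, whereas the tert-butyl ester at C19, axial and on a quaternary carbon, is far less accessible and less electrophilic and should remain.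

Step 9
Reactants: 13 tert-butyl (1S,4aS,8aR)-5-(hydroxymethyl)-1,4a,6-trimethyl-1,2,3,4,4a,7,8,8a-octahydronaphthalene-1-carboxylate
Product: 14 tert-butyl (1S,4aS,8aR)-5-(bromomethyl)-1,4a,6-trimethyl-1,2,3,4,4a,7,8,8a-octahydronaphthalene-1-carboxylate
Conditions: CBr4, PPh3, CH2Cl2, −20 → 0 °C; used at once
Reagents that add atoms: tetrabromomethane, BrC(Br)(Br)Br
Why: Appel reaction: the primary allylic alcohol is converted to the bromide under neutral conditions, with no acid that could cleave the tert-butyl ester or move the C8–C9 alkene; the bromide is taken on crude because it ionises easily.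

Step 10
Reactants: 14 tert-butyl (1S,4aS,8aR)-5-(bromomethyl)-1,4a,6-trimethyl-1,2,3,4,4a,7,8,8a-octahydronaphthalene-1-carboxylate; 15 methyl acetoacetate
Product: 16 tert-butyl (1S,4aS,8aR)-5-(5-methoxy-3,5-dioxopentyl)-1,4a,6-trimethyl-1,2,3,4,4a,7,8,8a-octahydronaphthalene-1-carboxylate
Conditions: 15, NaH, THF, 0 °C; n-BuLi, 0 °C; then 14, 0 °C → rt; aq. NH4Cl
Reagents that add atoms: none
Why: γ-Alkylation of an acetoacetate dianion: the terminal carbanion displaces the primary allylic bromide at C11 (SN2′ attack is closed because C8 is fully substituted), forming C11–C12 and bringing in C12–C15 in one piece.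

Step 11
Reactants: 16 tert-butyl (1S,4aS,8aR)-5-(5-methoxy-3,5-dioxopentyl)-1,4a,6-trimethyl-1,2,3,4,4a,7,8,8a-octahydronaphthalene-1-carboxylate
Product: 17 tert-butyl (1S,4aS,8aR)-5-{(3Z)-3-[(diethoxyphosphoryl)oxy]-5-methoxy-5-oxopent-3-en-1-yl}-1,4a,6-trimethyl-1,2,3,4,4a,7,8,8a-octahydronaphthalene-1-carboxylate
Conditions: NaH, Et2O, 0 °C; ClP(O)(OEt)2, 0 °C → rt
Reagents that add atoms: diethyl chlorophosphate, CCOP(=O)(Cl)OCC
Why: O-Phosphorylation of the chelated sodium enolate of a β-keto ester gives the Z enol phosphate, with the phosphate cis to the ester, as in the standard enol phosphate route to trisubstituted enoates.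

Step 12
Reactants: 17 tert-butyl (1S,4aS,8aR)-5-{(3Z)-3-[(diethoxyphosphoryl)oxy]-5-methoxy-5-oxopent-3-en-1-yl}-1,4a,6-trimethyl-1,2,3,4,4a,7,8,8a-octahydronaphthalene-1-carboxylate
Product: 18 tert-butyl (1S,4aS,8aR)-5-[(3E)-5-methoxy-3-methyl-5-oxopent-3-en-1-yl]-1,4a,6-trimethyl-1,2,3,4,4a,7,8,8a-octahydronaphthalene-1-carboxylate
Conditions: Me2CuLi (from MeLi and CuI), Et2O, −78 → −45 °C
Reagents that add atoms: lithium dimethylcuprate, [Li+].C[Cu-]C
Why: Cuprate substitution of a β-phosphoryloxy enoate (addition–elimination) proceeds with retention, so the methyl group C16 takes the place of the phosphate cis to the ester and the C13–C14 alkene is E; the hindered tert-butyl ester and the tetrasubstituted alkene are inert to the cuprate at low temperature.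

Step 13
Reactants: 18 tert-butyl (1S,4aS,8aR)-5-[(3E)-5-methoxy-3-methyl-5-oxopent-3-en-1-yl]-1,4a,6-trimethyl-1,2,3,4,4a,7,8,8a-octahydronaphthalene-1-carboxylate
Product: 20 (1S,4aS,8aR)-5-[(3E)-5-methoxy-3-methyl-5-oxopent-3-en-1-yl]-1,4a,6-trimethyl-1,2,3,4,4a,7,8,8a-octahydronaphthalene-1-carboxylic acid, via trimethylsilyl ester 19 (not isolated)
Conditions: Me3SiOTf, 2,6-lutidine, CH2Cl2, 0 °C; then pH 4 aqueous buffer
Reagents that add atoms: none
Why: Silyl triflate-mediated tert-butyl ester cleavage: silylation of the carbonyl oxygen is followed by loss of the tert-butyl group as 2-methylpropene (alkyl–oxygen fission, indifferent to the hindrance at C19); 2,6-lutidine keeps the medium free of protic acid so the C8–C9 alkene does not migrate, the methyl enoate is untouched, and silyl ester 19 hydrolyses on work-up.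

Step 14
Reactants: 20 (1S,4aS,8aR)-5-[(3E)-5-methoxy-3-methyl-5-oxopent-3-en-1-yl]-1,4a,6-trimethyl-1,2,3,4,4a,7,8,8a-octahydronaphthalene-1-carboxylic acid
Product: 21 (1S,4aS,8aR)-5-[(3E)-5-hydroxy-3-methylpent-3-en-1-yl]-1,4a,6-trimethyl-1,2,3,4,4a,7,8,8a-octahydronaphthalene-1-carboxylic acid
Conditions: iBu2AlH (4 equiv), CH2Cl2, −78 → −40 °C; Rochelle salt, then dilute citric acid
Reagents that add atoms: none
Why: 1,2-Reduction of an α,β-unsaturated ester to the allylic alcohol: the acid is first converted to an aluminium carboxylate which, being axial and neopentyl, should not be reduced at low temperature; the alkene geometry is not affected.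

Step 15
Reactants: 21 (1S,4aS,8aR)-5-[(3E)-5-hydroxy-3-methylpent-3-en-1-yl]-1,4a,6-trimethyl-1,2,3,4,4a,7,8,8a-octahydronaphthalene-1-carboxylic acid
Product: 22 (1S,4aS,8aR)-5-[(3E)-5-(acetyloxy)-3-methylpent-3-en-1-yl]-1,4a,6-trimethyl-1,2,3,4,4a,7,8,8a-octahydronaphthalene-1-carboxylic acid
Conditions: Ac2O, pyridine, DMAP (cat.), CH2Cl2, 0 °C → rt; then H2O
Reagents that add atoms: acetic anhydride, CC(=O)OC(C)=O
Why: Nucleophile-catalysed acetylation of the primary allylic alcohol: the hindered tertiary acid gives no lasting mixed anhydride, and any that forms is hydrolysed in the aqueous work-up.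

## Compound list

1 | tert-butyl 2-oxocyclohexane-1-carboxylate | O=C1CCCCC1C(=O)OC(C)(C)C | starting material
2 | L-valine tert-butyl ester, tert-butyl (2S)-2-amino-3-methylbutanoate | CC(C)[C@H](N)C(=O)OC(C)(C)C | starting material
3 | tert-butyl 2-{[(2S)-1-tert-butoxy-3-methyl-1-oxobutan-2-yl]amino}cyclohex-1-ene-1-carboxylate | CC(C)[C@H](NC1=C(C(=O)OC(C)(C)C)CCCC1)C(=O)OC(C)(C)C | intermediate
4 | tert-butyl (1S)-2-{[(2S)-1-tert-butoxy-3-methyl-1-oxobutan-2-yl]imino}-1-methylcyclohexane-1-carboxylate | CC(C)[C@H](N=C1CCCC[C@]1(C)C(=O)OC(C)(C)C)C(=O)OC(C)(C)C | intermediate (not isolated)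
5 | tert-butyl (1S)-1-methyl-2-oxocyclohexane-1-carboxylate | O=C1CCCC[C@]1(C)C(=O)OC(C)(C)C | intermediate
6 | tert-butyl (1S,3RS)-1,3-dimethyl-2-oxocyclohexane-1-carboxylate | O=C1C(C)CCC[C@]1(C)C(=O)OC(C)(C)C | intermediate
7 | tert-butyl (1S)-1,3-dimethyl-2-[(trifluoromethanesulfonyl)oxy]cyclohex-2-ene-1-carboxylate | FC(F)(F)S(=O)(=O)OC1=C(C)CCC[C@]1(C)C(=O)OC(C)(C)C | intermediate
8 | potassium vinyltrifluoroborate | C=C[B-](F)(F)F.[K+] | starting material
9 | tert-butyl (1S)-2-ethenyl-1,3-dimethylcyclohex-2-ene-1-carboxylate | C=CC1=C(C)CCC[C@]1(C)C(=O)OC(C)(C)C | intermediate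
10 | methyl but-2-ynoate | CC#CC(=O)OC | starting material
11 | 1-tert-butyl 5-methyl (1S,4aS)-1,4a,6-trimethyl-1,2,3,4,4a,7-hexahydronaphthalene-1,5-dicarboxylate | COC(=O)C1=C(C)CC=C2[C@@](C)(C(=O)OC(C)(C)C)CCC[C@]12C | intermediate
12 | 1-tert-butyl 5-methyl (1S,4aS,8aR)-1,4a,6-trimethyl-1,2,3,4,4a,7,8,8a-octahydronaphthalene-1,5-dicarboxylate | COC(=O)C1=C(C)CC[C@H]2[C@@](C)(C(=O)OC(C)(C)C)CCC[C@]12C | intermediate
13 | tert-butyl (1S,4aS,8aR)-5-(hydroxymethyl)-1,4a,6-trimethyl-1,2,3,4,4a,7,8,8a-octahydronaphthalene-1-carboxylate | OCC1=C(C)CC[C@H]2[C@@](C)(C(=O)OC(C)(C)C)CCC[C@]12C | intermediate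
14 | tert-butyl (1S,4aS,8aR)-5-(bromomethyl)-1,4a,6-trimethyl-1,2,3,4,4a,7,8,8a-octahydronaphthalene-1-carboxylate | BrCC1=C(C)CC[C@H]2[C@@](C)(C(=O)OC(C)(C)C)CCC[C@]12C | intermediate
15 | methyl acetoacetate | CC(=O)CC(=O)OC | starting material
16 | tert-butyl (1S,4aS,8aR)-5-(5-methoxy-3,5-dioxopentyl)-1,4a,6-trimethyl-1,2,3,4,4a,7,8,8a-octahydronaphthalene-1-carboxylate | COC(=O)CC(=O)CCC1=C(C)CC[C@H]2[C@@](C)(C(=O)OC(C)(C)C)CCC[C@]12C | intermediate
17 | tert-butyl (1S,4aS,8aR)-5-{(3Z)-3-[(diethoxyphosphoryl)oxy]-5-methoxy-5-oxopent-3-en-1-yl}-1,4a,6-trimethyl-1,2,3,4,4a,7,8,8a-octahydronaphthalene-1-carboxylate | COC(=O)/C=C(/CCC1=C(C)CC[C@H]2[C@@](C)(C(=O)OC(C)(C)C)CCC[C@]12C)OP(=O)(OCC)OCC | intermediate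
18 | tert-butyl (1S,4aS,8aR)-5-[(3E)-5-methoxy-3-methyl-5-oxopent-3-en-1-yl]-1,4a,6-trimethyl-1,2,3,4,4a,7,8,8a-octahydronaphthalene-1-carboxylate | COC(=O)/C=C(\C)CCC1=C(C)CC[C@H]2[C@@](C)(C(=O)OC(C)(C)C)CCC[C@]12C | intermediate
19 | trimethylsilyl (1S,4aS,8aR)-5-[(3E)-5-methoxy-3-methyl-5-oxopent-3-en-1-yl]-1,4a,6-trimethyl-1,2,3,4,4a,7,8,8a-octahydronaphthalene-1-carboxylate | COC(=O)/C=C(\C)CCC1=C(C)CC[C@H]2[C@@](C)(C(=O)O[Si](C)(C)C)CCC[C@]12C | intermediate (not isolated)
20 | (1S,4aS,8aR)-5-[(3E)-5-methoxy-3-methyl-5-oxopent-3-en-1-yl]-1,4a,6-trimethyl-1,2,3,4,4a,7,8,8a-octahydronaphthalene-1-carboxylic acid | COC(=O)/C=C(\C)CCC1=C(C)CC[C@H]2[C@@](C)(C(=O)O)CCC[C@]12C | intermediate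
21 | (1S,4aS,8aR)-5-[(3E)-5-hydroxy-3-methylpent-3-en-1-yl]-1,4a,6-trimethyl-1,2,3,4,4a,7,8,8a-octahydronaphthalene-1-carboxylic acid | OC/C=C(\C)CCC1=C(C)CC[C@H]2[C@@](C)(C(=O)O)CCC[C@]12C | intermediate
22 | (1S,4aS,8aR)-5-[(3E)-5-(acetyloxy)-3-methylpent-3-en-1-yl]-1,4a,6-trimethyl-1,2,3,4,4a,7,8,8a-octahydronaphthalene-1-carboxylic acid | CC(=O)OC/C=C(\C)CCC1=C(C)CC[C@H]2[C@@](C)(C(=O)O)CCC[C@]12C | target

## Step count and least certain steps

Total: 15 steps. Longest linear sequence: 15 steps (1 → 22); compounds 2, 8, 10 and 15 are bought.

**Step 6 (key step).** Two things may go wrong.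
- The cycloaddition may be too slow, because the diene must reach a strained s-cis form and create a quaternary centre.
- Facial discrimination at C10 may be poor. A chair-like approach of the ynoate on the ester face competes with the intended approach opposite the pseudoaxial ester, and which of the two is lower cannot be settled on paper. The relative configuration of 11 should therefore be secured before material is carried on.

Fallback, from 9 back to 13: the dienophile class and the mode of activation are changed. Commercial but-2-ynal is added to 9 under BF3·OEt2 in CH2Cl2 at −78 °C, where the conformational preference of the diene is expressed more strongly and the tert-butyl ester is safe. This gives tert-butyl (1S,4aS)-5-formyl-1,4a,6-trimethyl-1,2,3,4,4a,7-hexahydronaphthalene-1-carboxylate F1. Hydrogenation (H2, Pd/C) gives tert-butyl (1S,4aS,8aR)-5-formyl-1,4a,6-trimethyl-1,2,3,4,4a,7,8,8a-octahydronaphthalene-1-carboxylate F2, and NaBH4 in MeOH reduces only the aldehyde and returns to the route at 13. This also removes the need for ester discrimination in step 8.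

**Step 2.** The sense or the level of induction may fall short with so small an electrophile, through leakage to the other face of the aza-enolate. Fallback, from 1 directly to 5: catalytic asymmetric phase-transfer methylation of 1 (MeI, aqueous K2CO3, toluene, 0 °C) with a C2-symmetric N-spiro binaphthyl-derived quaternary ammonium bromide. This class of alkylation is established for exactly this tert-butyl keto ester, and the catalyst antipode is chosen by the same criterion as the auxiliary. The fallback makes no new compound (F0).

**Step 7.** Hydrogen may be delivered to the wrong face, or palladium may move the C5–C6 alkene into conjugation and begin to reduce the C8–C9 alkene. Fallback, from 11 directly to 12: hydrogen-atom-transfer hydrogenation with Mn(dpm)3 (dpm = 2,2,6,6-tetramethylheptane-3,5-dionate), PhSiH3 and tert-butyl hydroperoxide in isopropanol. A hydrogen atom is added to C6, and the tertiary C5 radical is quenched under thermodynamic control to the trans-decalin. The electron-poor tetrasubstituted enoate does not accept a hydrogen atom. No new compound is made (F0).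

**Step 10.** The strongly basic dianion may eliminate hydrogen bromide from the hindered allylic bromide instead of substituting it. Fallback, from 14 back to 18: a softer route through a methyl ketone.
- The sodium monoanion of 15 (NaH, THF) alkylates 14 at its central carbon to give tert-butyl (1S,4aS,8aR)-5-[2-(methoxycarbonyl)-3-oxobutyl]-1,4a,6-trimethyl-1,2,3,4,4a,7,8,8a-octahydronaphthalene-1-carboxylate F3.
- Krapcho dealkoxycarbonylation (LiCl, wet DMSO, heat) gives tert-butyl (1S,4aS,8aR)-1,4a,6-trimethyl-5-(3-oxobutyl)-1,2,3,4,4a,7,8,8a-octahydronaphthalene-1-carboxylate F4.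
- Horner–Wadsworth–Emmons olefination with trimethyl phosphonoacetate and NaH returns to the route at 18. This olefination is not stereospecific, so the Z isomer has to be removed by chromatography.

**Step 14.** The aluminium carboxylate may precipitate and hold back the reduction, or the acid may be partly reduced. Fallback, from 18 back to 21: the order of the two operations is reversed.
- iBu2AlH reduces 18 to tert-butyl (1S,4aS,8aR)-5-[(3E)-5-hydroxy-3-methylpent-3-en-1-yl]-1,4a,6-trimethyl-1,2,3,4,4a,7,8,8a-octahydronaphthalene-1-carboxylate F5, with the C19 ester still in place.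
- Me3SiOTf and 2,6-lutidine then silylate the alcohol and cleave the tert-butyl ester, giving trimethylsilyl (1S,4aS,8aR)-1,4a,6-trimethyl-5-{(3E)-3-methyl-5-[(trimethylsilyl)oxy]pent-3-en-1-yl}-1,2,3,4,4a,7,8,8a-octahydronaphthalene-1-carboxylate F6, which is not isolated.
- Mild aqueous acid removes both silyl groups and returns to the route at 21.

## Further compounds

F1 | step 6 | tert-butyl (1S,4aS)-5-formyl-1,4a,6-trimethyl-1,2,3,4,4a,7-hexahydronaphthalene-1-carboxylate | O=CC1=C(C)CC=C2[C@@](C)(C(=O)OC(C)(C)C)CCC[C@]12C
F2 | step 6 | tert-butyl (1S,4aS,8aR)-5-formyl-1,4a,6-trimethyl-1,2,3,4,4a,7,8,8a-octahydronaphthalene-1-carboxylate | O=CC1=C(C)CC[C@H]2[C@@](C)(C(=O)OC(C)(C)C)CCC[C@]12C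
F0 | step 2 | none | none
F0 | step 7 | none | none
F3 | step 10 | tert-butyl (1S,4aS,8aR)-5-[2-(methoxycarbonyl)-3-oxobutyl]-1,4a,6-trimethyl-1,2,3,4,4a,7,8,8a-octahydronaphthalene-1-carboxylate (both side-chain epimers) | COC(=O)C(CC1=C(C)CC[C@H]2[C@@](C)(C(=O)OC(C)(C)C)CCC[C@]12C)C(C)=O
F4 | step 10 | tert-butyl (1S,4aS,8aR)-1,4a,6-trimethyl-5-(3-oxobutyl)-1,2,3,4,4a,7,8,8a-octahydronaphthalene-1-carboxylate | CC(=O)CCC1=C(C)CC[C@H]2[C@@](C)(C(=O)OC(C)(C)C)CCC[C@]12C
F5 | step 14 | tert-butyl (1S,4aS,8aR)-5-[(3E)-5-hydroxy-3-methylpent-3-en-1-yl]-1,4a,6-trimethyl-1,2,3,4,4a,7,8,8a-octahydronaphthalene-1-carboxylate | OC/C=C(\C)CCC1=C(C)CC[C@H]2[C@@](C)(C(=O)OC(C)(C)C)CCC[C@]12C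
F6 | step 14 | trimethylsilyl (1S,4aS,8aR)-1,4a,6-trimethyl-5-{(3E)-3-methyl-5-[(trimethylsilyl)oxy]pent-3-en-1-yl}-1,2,3,4,4a,7,8,8a-octahydronaphthalene-1-carboxylate | C[Si](C)(C)OC/C=C(\C)CCC1=C(C)CC[C@H]2[C@@](C)(C(=O)O[Si](C)(C)C)CCC[C@]12C
A1 | alternative 1 | 3-methylcyclohex-2-en-1-one | CC1=CC(=O)CCC1
A2 | alternative 1 | diisobutyl{3-[(tert-butyldimethylsilyl)oxy]prop-1-en-2-yl}aluminium | CC(C)C[Al](CC(C)C)C(=C)CO[Si](C)(C)C(C)(C)C
A3 | alternative 1 | 3-(trimethylsilyl)but-3-en-2-one | CC(=O)C(=C)[Si](C)(C)C
A4 | alternative 1 | trans-3-[3-(tert-butyldimethylsilyloxy)prop-1-en-2-yl]-3-methyl-2-(3-oxobutyl)cyclohexan-1-one, C5 and C10 as in the target | CC(=O)CC[C@H]1C(=O)CCC[C@]1(C)C(=C)CO[Si](C)(C)C(C)(C)C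
A5 | alternative 2 | methyl 6-hydroxy-5-[(tert-butyldiphenylsilyloxy)methyl]-5,8a-dimethyl-2-oxodecahydronaphthalene-1-carboxylate, trans-fused, C19 axial | COC(=O)[C@H]1C(=O)CC[C@H]2[C@@](C)(CO[Si](c3ccccc3)(c3ccccc3)C(C)(C)C)[C@@H](O)CC[C@]12C
A6 | alternative 3 | 2,6-dimethylcyclohexa-2,5-diene-1,4-dione | CC1=CC(=O)C=C(C)C1=O
A7 | alternative 3 | (3E)-penta-1,3-diene | C/C=C/C=C
A8 | alternative 3 | 2,5,8a-trimethyl-4a,5,8,8a-tetrahydronaphthalene-1,4-dione, cis-fused endo adduct, C10 as in the target | CC1=CC(=O)[C@@H]2[C@H](C)C=CC[C@]2(C)C1=O
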